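Assumption: the target has no stereocentre and no configurationally stable axis, so it is a single achiral compound and no stereocontrol is needed.

**Retrosynthetic overview**
1. The depside C(acyl)–O bond is cut last: target ⇒ ring A phenol (methyl 4-hydroxy-2-methoxy-3,5,6-trimethylbenzoate) + the symmetric ring B dialdehyde (4,6-dihydroxy-2,5-dimethylbenzene-1,3-dicarbaldehyde). One of its two equivalent formyl groups is oxidatively esterified, so no ring B acid and no ring B protecting group is needed.
2. Ring A phenol ⇒ atraric acid: one-pot 4-O-benzylation/2-O-methylation, formylation of the only free ring CH, then one-pot hydrogenolysis (CHO → CH3, OBn → OH).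
3. Ring B dialdehyde ⇒ 2,5-dimethylresorcinol by double ortho-formylation.
4. No ring is built: both benzene rings are bought. Ring A is elaborated (3 steps), ring B is made (1 step), and the two are joined last.

**Route**

Step 1
Reactants: 1 methyl 2,4-dihydroxy-3,6-dimethylbenzoate (atraric acid)
Product: 3 methyl 4-(benzyloxy)-2-methoxy-3,6-dimethylbenzoate, via mono-benzyl ether 2 (not isolated)
Conditions: BnBr (1.05 equiv), K2CO3 (3 equiv), DMF, rt, 8 h; then MeI (3 equiv), 50 °C (sealed), 12 h
Reagents that add atoms: benzyl bromide BrCc1ccccc1; iodomethane CI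
Why: Williamson ether synthesis in two stages in one pot: the free 4-OH is benzylated at rt, while the 2-OH, hydrogen-bonded to the ester carbonyl, only reacts in the later forced methylation with excess MeI; no stereocentre is formed.

Step 2
Reactants: 3 methyl 4-(benzyloxy)-2-methoxy-3,6-dimethylbenzoate
Product: 5 methyl 4-(benzyloxy)-5-formyl-2-methoxy-3,6-dimethylbenzoate, via chloro ether 4 (not isolated)
Conditions: Cl2CHOMe (2 equiv), SnCl4 (2.5 equiv), CH2Cl2, −20 → 0 °C; then ice-cold 1 M HCl
Reagents that add atoms: dichloromethyl methyl ether COC(Cl)Cl; water O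
Why: Rieche formylation (Friedel–Crafts type) at C5, the only unsubstituted position of the ring, which is ortho to OBn and para to OMe, followed by hydrolysis of the chloro ether on work-up; the transient CH(Cl)OMe centre is racemic and is destroyed, and any benzyl ether cleavage here is harmless because step 3 removes the group anyway.

Step 3
Reactants: 5 methyl 4-(benzyloxy)-5-formyl-2-methoxy-3,6-dimethylbenzoate
Product: 8 methyl 4-hydroxy-2-methoxy-3,5,6-trimethylbenzoate, via free-phenol aldehyde 6 (not isolated), via benzylic alcohol 7 (not isolated)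
Conditions: H2 (4 bar), 10% Pd/C, AcOH, cat. HCl, 40 °C
Reagents that add atoms: none
Why: Catalytic hydrogenolysis: the benzyl ether is cleaved, the ortho-hydroxy benzaldehyde is hydrogenated to the benzylic alcohol, and under acid this ionises (ortho-quinone methide/benzylic cation) and is reduced to the methyl group, while the ester and methyl ether are inert; no stereocentre is formed.

Step 4
Reactants: 9 2,5-dimethylbenzene-1,3-diol (2,5-dimethylresorcinol)
Product: 11 4,6-dihydroxy-2,5-dimethylbenzene-1,3-dicarbaldehyde, via bis-aldimine 10 (not isolated)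
Conditions: hexamethylenetetramine (4 equiv), CF3CO2H, 90 °C, 16 h; then 3 M HCl, 60 °C, 2 h
Reagents that add atoms: hexamethylenetetramine C1N2CN3CN1CN(C2)C3; water O
Why: Duff reaction in CF3CO2H: C4 and C6 are the only free ring positions and each is ortho to one hydroxyl and para to the other, so aminomethylation, internal hydride transfer to the iminium stage and acid hydrolysis give the symmetric dialdehyde; no stereocentre is formed.

Step 5
Reactants: 8 methyl 4-hydroxy-2-methoxy-3,5,6-trimethylbenzoate (1 equiv); 11 4,6-dihydroxy-2,5-dimethylbenzene-1,3-dicarbaldehyde (2 equiv, excess recovered)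
Product: 12 3-methoxy-4-(methoxycarbonyl)-2,5,6-trimethylphenyl 3-formyl-4,6-dihydroxy-2,5-dimethylbenzoate (target)
Conditions: 1,4-dimethyl-1,2,4-triazolium iodide (15 mol%), DBU (1.2 equiv), 3,3',5,5'-tetra-tert-butyl-4,4'-diphenoquinone (1.0 equiv), 4 Å MS, THF, 40 °C
Reagents that add atoms: none
Why: Proposed new method: the small N-methyl triazolylidene adds to one of the two equivalent, hydrogen-bond-activated formyl groups of 11, the Breslow intermediate is oxidised by the diphenoquinone to an acyl azolium, and this ortho-hydroxy acyl azolium can shed the carbene (E1cB) to a flat, unhindered ortho-quinone ketene that the 2,6-disubstituted phenol 8 captures at its sp carbon to give the aryl ester; any ester formed with the more acidic phenols of 11 is an active ester that reverts and funnels to the depside, and mono-oxidation is enforced by the oxidant being limiting and 11 being in excess; the closest known reaction type is carbene-catalysed oxidative esterification of aldehydes with alcohols and phenols using this quinone oxidant, not yet shown for a di-ortho-substituted bis-salicylaldehyde, for desymmetrising mono-oxidation of such a dialdehyde, or for a 2,6-disubstituted phenol partner; no stereocentre is formed.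

**Compound list**
1 | methyl 2,4-dihydroxy-3,6-dimethylbenzoate (atraric acid) | COC(=O)c1c(C)cc(O)c(C)c1O | starting material
2 | methyl 4-(benzyloxy)-2-hydroxy-3,6-dimethylbenzoate | COC(=O)c1c(C)cc(OCc2ccccc2)c(C)c1O | intermediate
3 | methyl 4-(benzyloxy)-2-methoxy-3,6-dimethylbenzoate | COC(=O)c1c(C)cc(OCc2ccccc2)c(C)c1OC | intermediate
4 | methyl 4-(benzyloxy)-5-[chloro(methoxy)methyl]-2-methoxy-3,6-dimethylbenzoate (racemic, transient) | COC(=O)c1c(C)c(C(Cl)OC)c(OCc2ccccc2)c(C)c1OC | intermediate
5 | methyl 4-(benzyloxy)-5-formyl-2-methoxy-3,6-dimethylbenzoate | COC(=O)c1c(C)c(C=O)c(OCc2ccccc2)c(C)c1OC | intermediate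
6 | methyl 5-formyl-4-hydroxy-2-methoxy-3,6-dimethylbenzoate | COC(=O)c1c(C)c(C=O)c(O)c(C)c1OC | intermediate
7 | methyl 4-hydroxy-5-(hydroxymethyl)-2-methoxy-3,6-dimethylbenzoate | COC(=O)c1c(C)c(CO)c(O)c(C)c1OC | intermediate
8 | methyl 4-hydroxy-2-methoxy-3,5,6-trimethylbenzoate | COC(=O)c1c(C)c(C)c(O)c(C)c1OC | intermediate
9 | 2,5-dimethylbenzene-1,3-diol (2,5-dimethylresorcinol) | Cc1cc(O)c(C)c(O)c1 | starting material
10 | 4,6-bis(iminomethyl)-2,5-dimethylbenzene-1,3-diol (present as its iminium trifluoroacetate) | N=Cc1c(C)c(C=N)c(O)c(C)c1O | intermediate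
11 | 4,6-dihydroxy-2,5-dimethylbenzene-1,3-dicarbaldehyde | O=Cc1c(C)c(C=O)c(O)c(C)c1O | intermediate
12 | 3-methoxy-4-(methoxycarbonyl)-2,5,6-trimethylphenyl 3-formyl-4,6-dihydroxy-2,5-dimethylbenzoate | COC(=O)c1c(C)c(C)c(OC(=O)c2c(C)c(C=O)c(O)c(C)c2O)c(C)c1OC | target

**Totals**
Total step count: 5. Longest linear sequence: 4 steps (1 → 3 → 5 → 8 → 12).

**Steps most likely to fail, with fallbacks**

Step 5 (the proposed new oxidative mono-esterification) is the main risk. The carbene may add slowly to the hindered, electron-rich, partly deprotonated aldehyde; the phenols of 11 may compete as nucleophiles; and some bis-ester may form. The fallback uses known chemistry, sets out from 11 and comes back at 12. One formyl group of 11 is oxidised with NaClO2 (1.0 equiv) and sulfamic acid in aqueous dioxane at 0 °C (Lindgren–Pinnick oxidation) to 3-formyl-4,6-dihydroxy-2,5-dimethylbenzoic acid F1, which is separated from unreacted 11. F1 is then activated with trifluoroacetic anhydride in toluene at rt as the mixed anhydride 3-formyl-4,6-dihydroxy-2,5-dimethylbenzoic trifluoroacetic anhydride F2 and condensed in the same flask with phenol 8 to give 12. This is the classical depside esterification; both phenols of F1 are hydrogen-bonded to a neighbouring carbonyl and do not need protection.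

Step 2 (Rieche formylation) may be sluggish at the congested C5 flanked by OBn and CH3, or may be accompanied by Lewis-acid debenzylation and benzyl transfer. The fallback sets out from 3 and comes back at 8, bypassing steps 2 and 3. Ring bromination of 3 at its only free position with NBS in MeCN gives methyl 4-(benzyloxy)-5-bromo-2-methoxy-3,6-dimethylbenzoate F3. Suzuki–Miyaura methylation with trimethylboroxine (Pd(OAc)2, SPhos, K3PO4, toluene/water, 100 °C) gives methyl 4-(benzyloxy)-2-methoxy-3,5,6-trimethylbenzoate F4. Hydrogenolysis (H2, 10% Pd/C, EtOAc) then gives 8.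

Step 4 (double Duff formylation) may stop at the mono-aldehyde or give tar with the very electron-rich free resorcinol. The fallback sets out from 9 and comes back at 11. O-Methylation (Me2SO4, K2CO3, acetone, reflux) gives 1,3-dimethoxy-2,5-dimethylbenzene F5. Double Rieche formylation (excess Cl2CHOMe, TiCl4, CH2Cl2, 0 °C → rt) goes through 4,6-bis[chloro(methoxy)methyl]-1,3-dimethoxy-2,5-dimethylbenzene F6, not isolated, and gives after aqueous work-up 4,6-dimethoxy-2,5-dimethylbenzene-1,3-dicarbaldehyde F7. Chelation-assisted cleavage of both methyl ethers, each ortho to a formyl group, with BCl3 in CH2Cl2 (−78 → 0 °C) gives 11.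

**Further compounds**
F1 | step 5 | 3-formyl-4,6-dihydroxy-2,5-dimethylbenzoic acid | OC(=O)c1c(C)c(C=O)c(O)c(C)c1O
F2 | step 5 | 3-formyl-4,6-dihydroxy-2,5-dimethylbenzoic trifluoroacetic anhydride | O=C(OC(=O)C(F)(F)F)c1c(C)c(C=O)c(O)c(C)c1O
F3 | step 2 | methyl 4-(benzyloxy)-5-bromo-2-methoxy-3,6-dimethylbenzoate | COC(=O)c1c(C)c(Br)c(OCc2ccccc2)c(C)c1OC
F4 | step 2 | methyl 4-(benzyloxy)-2-methoxy-3,5,6-trimethylbenzoate | COC(=O)c1c(C)c(C)c(OCc2ccccc2)c(C)c1OC
F5 | step 4 | 1,3-dimethoxy-2,5-dimethylbenzene | COc1cc(C)cc(OC)c1C
F6 | step 4 | 4,6-bis[chloro(methoxy)methyl]-1,3-dimethoxy-2,5-dimethylbenzene | COc1c(C)c(OC)c(C(Cl)OC)c(C)c1C(Cl)OC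
F7 | step 4 | 4,6-dimethoxy-2,5-dimethylbenzene-1,3-dicarbaldehyde | COc1c(C)c(OC)c(C=O)c(C)c1C=O
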